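**Plan**
Cuts: (a) both phenols go back to 4-methoxybenzyl ethers; (b) the bond between the ring A carbonyl carbon and the central CH2 is cut (crossed Claisen condensation of a ring A methyl benzoate with a ring B acetophenone); (c) in ring A the C4–O and C3–CH2(prenyl) bonds are cut together; (d) in ring B the C3–CH2(prenyl) bond is cut (Stille coupling).
Enabling feature: ring A carries OMe on C2, prenyl on C3 and oxygen on C4, three neighbouring carbons. C3 and C4 can therefore be the two carbons of an aryne polarised by the C2 methoxy group. An ether R–O–CMe2–CH=CH2 then gives its oxygen to C4 and its alkene terminus to C3.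
Forward order: both benzene rings are bought and no ring is formed. The ring A piece is made in steps 1–5 and the ring B piece in steps 6–8. The chain is joined in step 9 and the phenols are freed in step 10.
Stereochemistry: the target has no stereocentre and both alkenes end in CMe2, so nothing has to be set.

Key step: step 5

Assumption: the 1,3-diketones of the last two steps are drawn as diketo tautomers, although they should exist largely as chelated enols.

Step 1
Reactants: 1 methyl 2,4-dihydroxybenzoate
Product: 2 methyl 2,4-dihydroxy-3-iodobenzoate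
Conditions: I2 (1.0 equiv), NaHCO3, THF–H2O, 0 °C → rt
Reagents that add atoms: iodine, [I][I]
Why: Electrophilic aromatic iodination under phenoxide control should go to C3, the carbon ortho to both oxygens, as in the bicarbonate iodination of resorcinol at its 2-position, and one equivalent of iodine limits attack at C5.

Step 2
Reactants: 2 methyl 2,4-dihydroxy-3-iodobenzoate
Product: 3 methyl 2-hydroxy-3-iodo-4-{[(trifluoromethyl)sulfonyl]oxy}benzoate
Conditions: Tf2O (1.05 equiv), pyridine, CH2Cl2, −20 → 0 °C
Reagents that add atoms: trifluoromethanesulfonic anhydride (Tf2O), O=S(=O)(OS(=O)(=O)C(F)(F)F)C(F)(F)F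
Why: Selective O-sulfonylation, because the 2-hydroxyl is held in a hydrogen bond to the ester carbonyl and one equivalent of anhydride should take the free, more acidic 4-hydroxyl.

Step 3
Reactants: 3 methyl 2-hydroxy-3-iodo-4-{[(trifluoromethyl)sulfonyl]oxy}benzoate
Product: 4 methyl 3-iodo-2-methoxy-4-{[(trifluoromethyl)sulfonyl]oxy}benzoate
Conditions: MeI, K2CO3, DMF, rt
Reagents that add atoms: iodomethane (MeI), CI
Why: Williamson O-methylation, in which carbonate in a dipolar aprotic solvent opens the chelate while the aryl triflate and aryl iodide stay inert at room temperature.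

Step 4
Reactants: 5 2-methylbut-3-en-2-ol; 6 4-methoxybenzyl chloride
Product: 7 1-methoxy-4-{[(2-methylbut-3-en-2-yl)oxy]methyl}benzene
Conditions: NaH, Bu4NI (cat.), THF–DMF, 0 °C → rt
Reagents that add atoms: none
Why: Williamson ether synthesis of a tertiary alkoxide with a benzylic halide that cannot eliminate, run under basic conditions so that the tertiary allylic alcohol is never ionised.

Step 5
Reactants: 4 methyl 3-iodo-2-methoxy-4-{[(trifluoromethyl)sulfonyl]oxy}benzoate; 7 1-methoxy-4-{[(2-methylbut-3-en-2-yl)oxy]methyl}benzene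
Product: 11 methyl 2-methoxy-4-[(4-methoxybenzyl)oxy]-3-(3-methylbut-2-en-1-yl)benzoate, via arylmagnesium chloride 8 (not isolated), via C3–C4 aryne 9 (not isolated), via aryl anion–oxonium zwitterion 10 (not isolated)
Conditions: Me3SiCH2MgCl (1.2 equiv, Et2O stripped, stock in PhMe, slow addition), 7 (8 equiv), PhMe, −78 °C → rt
Reagents that add atoms: none
Why: Proposed new method: iodine–magnesium exchange at C3 gives 8, which expels triflate to release aryne 9; the ether oxygen of 7 adds to C4 and zwitterion 10 collapses through the six-atom array C3–C4–O–CMe2–CH=CH2, with C3 bonding to the terminal CH2 as the O–CMe2 bond breaks, so the C4–O and C3–CH2 bonds arise in one operation. The closest known reaction types are the aryne aza-Claisen rearrangement of tertiary allylamines and the addition of ethers to arynes through oxonium intermediates, but an acyclic tertiary allyl ether has not been used in this way. Oxygen must attack C4 and not C3, and the C2 methoxy group secures this, since its σ-withdrawal widens the aryne angle at C4 and stabilises the charge that builds up at C3, the usual meta selectivity of 3-methoxyarynes. The dimethylallyl group must migrate rather than the benzyl group: its tertiary allylic C–O bond is the weakest and most crowded in the oxonium, it alone reaches C3 through a six-membered transition state, and the allyl inversion turns the 1,1-dimethylallyl unit into the linear prenyl group. The silylmethyl Grignard reagent should exchange with the iodide faster than it attacks the ester or the aryne, and an ether-free medium with 7 in large excess keeps solvent oxygen from competing. No ring closes and no stereocentre is formed.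

Step 6
Reactants: 12 4-hydroxyacetophenone
Product: 13 1-(4-hydroxy-3-iodophenyl)ethanone
Conditions: NIS (1.0 equiv), TsOH·H2O (10 mol %), MeCN, rt
Reagents that add atoms: N-iodosuccinimide (NIS), O=C1CCC(=O)N1I
Why: Acid-activated electrophilic aromatic iodination, directed ortho to the hydroxyl because the para position is blocked by the acetyl group, with one equivalent of reagent limiting diiodination.

Step 7
Reactants: 13 1-(4-hydroxy-3-iodophenyl)ethanone; 6 4-methoxybenzyl chloride
Product: 14 1-{3-iodo-4-[(4-methoxybenzyl)oxy]phenyl}ethanone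
Conditions: K2CO3, DMF, 50 °C
Reagents that add atoms: none
Why: Williamson O-benzylation of an acidic phenol with a base too weak to enolise the methyl ketone, which gives ring B the same protecting group as ring A.

Step 8
Reactants: 14 1-{3-iodo-4-[(4-methoxybenzyl)oxy]phenyl}ethanone; 15 tributyl(3-methylbut-2-en-1-yl)stannane
Product: 16 1-{4-[(4-methoxybenzyl)oxy]-3-(3-methylbut-2-en-1-yl)phenyl}ethanone
Conditions: Pd(PPh3)4 (5 mol %), DMF, 90 °C
Reagents that add atoms: none
Why: Stille cross-coupling, in which zerovalent palladium inserts into the carbon–iodine bond and reductive elimination from the less hindered allyl terminus should deliver the linear prenyl arene, a standard way of prenylating aryl halides.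

Step 9
Reactants: 11 methyl 2-methoxy-4-[(4-methoxybenzyl)oxy]-3-(3-methylbut-2-en-1-yl)benzoate; 16 1-{4-[(4-methoxybenzyl)oxy]-3-(3-methylbut-2-en-1-yl)phenyl}ethanone
Product: 17 1-{2-methoxy-4-[(4-methoxybenzyl)oxy]-3-(3-methylbut-2-en-1-yl)phenyl}-3-{4-[(4-methoxybenzyl)oxy]-3-(3-methylbut-2-en-1-yl)phenyl}propane-1,3-dione
Conditions: NaH (2.5 equiv), THF, 65 °C; then cold 1 M HCl
Reagents that add atoms: none
Why: Crossed Claisen condensation in which only 16 is enolisable and 11 is the sole acyl donor, driven by irreversible deprotonation of the 1,3-diketone formed, as in the standard preparation of dibenzoylmethanes.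

Step 10
Reactants: 17 1-{2-methoxy-4-[(4-methoxybenzyl)oxy]-3-(3-methylbut-2-en-1-yl)phenyl}-3-{4-[(4-methoxybenzyl)oxy]-3-(3-methylbut-2-en-1-yl)phenyl}propane-1,3-dione
Product: 18 1-[4-hydroxy-2-methoxy-3-(3-methylbut-2-en-1-yl)phenyl]-3-[4-hydroxy-3-(3-methylbut-2-en-1-yl)phenyl]propane-1,3-dione (CNP0167758.0)
Conditions: MgBr2·OEt2 (6 equiv), Me2S (excess), CH2Cl2, 0 °C → rt; then cold 0.5 M HCl
Reagents that add atoms: none
Why: Lewis acid-assisted nucleophilic cleavage of 4-methoxybenzyl ethers, in which magnesium activates each aryl benzyl ether oxygen and the soft sulfide takes the benzylic carbon, so that no strong Brønsted acid or free benzyl cation meets the prenyl groups, the enolised diketone or the C2 methyl ether.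

**Compound list**
1 | methyl 2,4-dihydroxybenzoate | COC(=O)c1ccc(O)cc1O | starting material
2 | methyl 2,4-dihydroxy-3-iodobenzoate | Ic1c(O)ccc(C(=O)OC)c1O | intermediate
3 | methyl 2-hydroxy-3-iodo-4-{[(trifluoromethyl)sulfonyl]oxy}benzoate | Ic1c(OS(=O)(=O)C(F)(F)F)ccc(C(=O)OC)c1O | intermediate
4 | methyl 3-iodo-2-methoxy-4-{[(trifluoromethyl)sulfonyl]oxy}benzoate | Ic1c(OS(=O)(=O)C(F)(F)F)ccc(C(=O)OC)c1OC | intermediate
5 | 2-methylbut-3-en-2-ol | C=CC(C)(C)O | starting material
6 | 4-methoxybenzyl chloride | COc1ccc(CCl)cc1 | starting material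
7 | 1-methoxy-4-{[(2-methylbut-3-en-2-yl)oxy]methyl}benzene | COc1ccc(COC(C)(C)C=C)cc1 | intermediate
8 | [2-methoxy-3-(methoxycarbonyl)-6-{[(trifluoromethyl)sulfonyl]oxy}phenyl]magnesium chloride | COC(=O)c1ccc(OS(=O)(=O)C(F)(F)F)c([Mg]Cl)c1OC | intermediate
9 | methyl 3,4-didehydro-2-methoxybenzoate (C3–C4 aryne) | COC(=O)C1=C(OC)C#CC=C1 | intermediate
10 | zwitterion of ring A: carbanion at C3, aryl(4-methoxybenzyl)(2-methylbut-3-en-2-yl)oxonium at C4 | COC(=O)c1ccc([O+](Cc2ccc(OC)cc2)C(C)(C)C=C)[c-]c1OC | intermediate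
11 | methyl 2-methoxy-4-[(4-methoxybenzyl)oxy]-3-(3-methylbut-2-en-1-yl)benzoate | COC(=O)c1ccc(OCc2ccc(OC)cc2)c(CC=C(C)C)c1OC | intermediate
12 | 4-hydroxyacetophenone | CC(=O)c1ccc(O)cc1 | starting material
13 | 1-(4-hydroxy-3-iodophenyl)ethanone | Ic1cc(C(C)=O)ccc1O | intermediate
14 | 1-{3-iodo-4-[(4-methoxybenzyl)oxy]phenyl}ethanone | Ic1cc(C(C)=O)ccc1OCc2ccc(OC)cc2 | intermediate
15 | tributyl(3-methylbut-2-en-1-yl)stannane | CCCC[Sn](CCCC)(CCCC)CC=C(C)C | starting material
16 | 1-{4-[(4-methoxybenzyl)oxy]-3-(3-methylbut-2-en-1-yl)phenyl}ethanone | CC(=O)c1ccc(OCc2ccc(OC)cc2)c(CC=C(C)C)c1 | intermediate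
17 | 1-{2-methoxy-4-[(4-methoxybenzyl)oxy]-3-(3-methylbut-2-en-1-yl)phenyl}-3-{4-[(4-methoxybenzyl)oxy]-3-(3-methylbut-2-en-1-yl)phenyl}propane-1,3-dione | COc1c(C(=O)CC(=O)c2ccc(OCc3ccc(OC)cc3)c(CC=C(C)C)c2)ccc(OCc2ccc(OC)cc2)c1CC=C(C)C | intermediate
18 | 1-[4-hydroxy-2-methoxy-3-(3-methylbut-2-en-1-yl)phenyl]-3-[4-hydroxy-3-(3-methylbut-2-en-1-yl)phenyl]propane-1,3-dione | COc1c(C(=O)CC(=O)c2ccc(O)c(CC=C(C)C)c2)ccc(O)c1CC=C(C)C | target

**Step count**
Total steps: 10. Longest linear sequence: 6 steps (steps 1, 2, 3, 5, 9, 10).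

**Steps most likely to fail**

Step 5.
- Risk: The crowded ether oxygen may be too weak a nucleophile to intercept the aryne before the Grignard reagent, the arylmagnesium precursor or the solvent consumes it.
- Risk: The zwitterion may decay by proton transfer from the benzylic CH2 or from a CMe2 methyl group, or by migration of the benzyl group, instead of the allyl shift.
- Fallback: known cross-coupling chemistry, setting out from 2 and returning at 11. The unchelated 4-hydroxyl of 2 is alkylated with 6 (K2CO3, acetone, 50 °C) to methyl 2-hydroxy-3-iodo-4-[(4-methoxybenzyl)oxy]benzoate F1. The chelated 2-hydroxyl is then methylated (MeI, K2CO3, DMF, rt) to methyl 3-iodo-2-methoxy-4-[(4-methoxybenzyl)oxy]benzoate F2. Stille coupling of F2 with 15 (Pd(PPh3)4, DMF, 100 °C) should give 11.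

Step 10.
- Risk: The freed ortho-prenylphenols may cyclise onto their alkenes if acid builds up.
- Risk: The benzyl unit may be transferred to the enolic carbon or to the phenol rings.
- Risk: Chelated magnesium may strip the C2 methyl ether.
- Fallback: the benzyl-type groups are exchanged for methoxymethyl ethers before the fragments are joined, because mild acid hydrolysis of such acetals beside ortho-prenyl groups is routine for prenylated acylphenols. The detour sets out from 11 and 13 and returns at 18.
 - Ring A piece: oxidative debenzylation of 11 (DDQ, CH2Cl2–pH 7 buffer, 0 °C) should give methyl 4-hydroxy-2-methoxy-3-(3-methylbut-2-en-1-yl)benzoate F3. This is capped (MOMCl, iPr2NEt, CH2Cl2) as methyl 2-methoxy-4-(methoxymethoxy)-3-(3-methylbut-2-en-1-yl)benzoate F4.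
 - Ring B piece: iodophenol 13 is capped in the same way as 1-[3-iodo-4-(methoxymethoxy)phenyl]ethanone F5. Coupling with 15 (Pd(PPh3)4, DMF, 90 °C) should give 1-[4-(methoxymethoxy)-3-(3-methylbut-2-en-1-yl)phenyl]ethanone F6.
 - Joining and release: condensation of F4 with F6 (NaH, THF, 65 °C) should give 1-[2-methoxy-4-(methoxymethoxy)-3-(3-methylbut-2-en-1-yl)phenyl]-3-[4-(methoxymethoxy)-3-(3-methylbut-2-en-1-yl)phenyl]propane-1,3-dione F7. Brief warming with dilute HCl in MeOH should then release 18.

Step 9.
- Risk: Acylation by an electron-rich, ortho-substituted benzoate may be so slow that self-condensation of the ketone takes over.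
- Fallback: the acylation is replaced by an aldol addition and oxidation, setting out from 11 (with 16) and returning at 17. Reduction of 11 (DIBAL-H, CH2Cl2, −78 → 0 °C) should give {2-methoxy-4-[(4-methoxybenzyl)oxy]-3-(3-methylbut-2-en-1-yl)phenyl}methanol F8. Oxidation (MnO2, CH2Cl2) should give 2-methoxy-4-[(4-methoxybenzyl)oxy]-3-(3-methylbut-2-en-1-yl)benzaldehyde F9. Addition of the lithium enolate of 16 (LDA, THF, −78 °C) should give racemic 3-hydroxy-3-{2-methoxy-4-[(4-methoxybenzyl)oxy]-3-(3-methylbut-2-en-1-yl)phenyl}-1-{4-[(4-methoxybenzyl)oxy]-3-(3-methylbut-2-en-1-yl)phenyl}propan-1-one F10. Dess–Martin oxidation (CH2Cl2, NaHCO3) erases its single stereocentre and should give 17.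

**Further compounds**
F1 | step 5 | methyl 2-hydroxy-3-iodo-4-[(4-methoxybenzyl)oxy]benzoate | Ic1c(OCc2ccc(OC)cc2)ccc(C(=O)OC)c1O
F2 | step 5 | methyl 3-iodo-2-methoxy-4-[(4-methoxybenzyl)oxy]benzoate | Ic1c(OCc2ccc(OC)cc2)ccc(C(=O)OC)c1OC
F3 | step 10 | methyl 4-hydroxy-2-methoxy-3-(3-methylbut-2-en-1-yl)benzoate | COC(=O)c1ccc(O)c(CC=C(C)C)c1OC
F4 | step 10 | methyl 2-methoxy-4-(methoxymethoxy)-3-(3-methylbut-2-en-1-yl)benzoate | COCOc1ccc(C(=O)OC)c(OC)c1CC=C(C)C
F5 | step 10 | 1-[3-iodo-4-(methoxymethoxy)phenyl]ethanone | COCOc1ccc(C(C)=O)cc1I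
F6 | step 10 | 1-[4-(methoxymethoxy)-3-(3-methylbut-2-en-1-yl)phenyl]ethanone | COCOc1ccc(C(C)=O)cc1CC=C(C)C
F7 | step 10 | 1-[2-methoxy-4-(methoxymethoxy)-3-(3-methylbut-2-en-1-yl)phenyl]-3-[4-(methoxymethoxy)-3-(3-methylbut-2-en-1-yl)phenyl]propane-1,3-dione | COCOc1ccc(C(=O)CC(=O)c2ccc(OCOC)c(CC=C(C)C)c2OC)cc1CC=C(C)C
F8 | step 9 | {2-methoxy-4-[(4-methoxybenzyl)oxy]-3-(3-methylbut-2-en-1-yl)phenyl}methanol | OCc1ccc(OCc2ccc(OC)cc2)c(CC=C(C)C)c1OC
F9 | step 9 | 2-methoxy-4-[(4-methoxybenzyl)oxy]-3-(3-methylbut-2-en-1-yl)benzaldehyde | O=Cc1ccc(OCc2ccc(OC)cc2)c(CC=C(C)C)c1OC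
F10 | step 9 | racemic 3-hydroxy-3-{2-methoxy-4-[(4-methoxybenzyl)oxy]-3-(3-methylbut-2-en-1-yl)phenyl}-1-{4-[(4-methoxybenzyl)oxy]-3-(3-methylbut-2-en-1-yl)phenyl}propan-1-one | COc1c(C(O)CC(=O)c2ccc(OCc3ccc(OC)cc3)c(CC=C(C)C)c2)ccc(OCc2ccc(OC)cc2)c1CC=C(C)C
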